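**Retrosynthetic overview**
1. Target 30 ⇐ desilylation, outer-face epoxidation of the 1(10)-alkene, and oxidation/CBS adjustment of C3 ⇐ macrocyclic allylic alcohol 26.
2. Ten-membered ring ⇐ intramolecular Nozaki–Hiyama–Kishi closure of C3–C4 from iodo-aldehyde 25.
3. C8 isobutyrate ⇐ Mitsunobu inversion of the C8 alcohol 21.
4. Key disconnection C7–C8: intermolecular CrCl2 carbonyl allylation of aldehyde 20 with bromomethyl butenolide 11, which sets C7 and C8 and unveils the α-methylene lactone.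
5. Ring order: butenolide (RCM) → ten-membered carbocycle → oxirane. 11 comes from propargyl alcohol and crotonaldehyde (Sharpless kinetic resolution sets C6); 20 comes from but-3-yn-1-ol and oxirane (Negishi carboalumination).

Assumption: germacrane numbering (C1–C15) is used in the explanations, and the target is read as the 1β,10α-epoxy-3β,15-dihydroxy-8β-isobutyryloxy heliangolide (1R,3S,4Z,6R,7R,8R,10R).

**Route**

Step 1
Reactants: 1 prop-2-yn-1-ol
Product: 2 tert-butyldimethyl(prop-2-yn-1-yloxy)silane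
Conditions: TBSCl, imidazole, CH2Cl2, 0 °C to rt
Reagents that add atoms: TBSCl (tert-butyldimethylsilyl chloride), CC(C)(C)[Si](C)(C)Cl
Why: Silyl ether formation protects the future C15 hydroxyl through to the last step.

Step 2
Reactants: 2 tert-butyldimethyl(prop-2-yn-1-yloxy)silane; 3 (E)-but-2-enal
Product: 5 rac-(5E)-1-[(tert-butyldimethylsilyl)oxy]hept-5-en-2-yn-4-ol, via lithium acetylide 4 (not isolated)
Conditions: n-BuLi, THF, −78 °C; then 3, −78 to 0 °C; H2O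
Reagents that add atoms: none
Why: 1,2-Addition of a lithium acetylide to an enal (alkynylation) gives the racemic carbinol that becomes C6.

Step 3
Reactants: 5 rac-(5E)-1-[(tert-butyldimethylsilyl)oxy]hept-5-en-2-yn-4-ol
Product: 6 (4S,5E)-1-[(tert-butyldimethylsilyl)oxy]hept-5-en-2-yn-4-ol
Conditions: Ti(OiPr)4 (10 mol %), L-(+)-diisopropyl tartrate (15 mol %), t-BuOOH (0.6 equiv), 4 Å MS, CH2Cl2, −20 °C, stopped near 55% conversion
Reagents that add atoms: none
Why: Sharpless kinetic resolution: with L-(+)-tartrate the (R)-alcohol is epoxidised at its propenyl group much faster, so (S)-6 is recovered (at most about 45%) and fixes C6.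

Step 4
Reactants: 6 (4S,5E)-1-[(tert-butyldimethylsilyl)oxy]hept-5-en-2-yn-4-ol
Product: 8 (2Z,4S,5E)-1-[(tert-butyldimethylsilyl)oxy]-2-iodohepta-2,5-dien-4-ol, via cyclic vinylalanate 7 (not isolated)
Conditions: NaAlH2(OCH2CH2OMe)2, THF, 0 °C; then I2, −78 to 0 °C
Reagents that add atoms: iodine, [I][I]
Why: Hydroxyl-directed trans-hydroalumination of the propargylic alcohol, then iodinolysis, puts iodine on the distal carbon (future C4) cis to the carbinol, which is the ring-alkene geometry needed.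

Step 5
Reactants: 8 (2Z,4S,5E)-1-[(tert-butyldimethylsilyl)oxy]-2-iodohepta-2,5-dien-4-ol; 9 2-(bromomethyl)prop-2-enoic acid
Product: 10 (2Z,4S,5E)-1-[(tert-butyldimethylsilyl)oxy]-2-iodohepta-2,5-dien-4-yl 2-(bromomethyl)prop-2-enoate
Conditions: N,N'-diisopropylcarbodiimide, DMAP (5 mol %), CH2Cl2, 0 °C
Reagents that add atoms: none
Why: Steglich esterification at low temperature with only catalytic DMAP acylates the secondary alcohol without touching the allylic bromide or the stereocenter.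

Step 6
Reactants: 10 (2Z,4S,5E)-1-[(tert-butyldimethylsilyl)oxy]-2-iodohepta-2,5-dien-4-yl 2-(bromomethyl)prop-2-enoate
Product: 11 (5S)-3-(bromomethyl)-5-[(1Z)-3-[(tert-butyldimethylsilyl)oxy]-2-iodoprop-1-en-1-yl]furan-2(5H)-one
Conditions: second-generation Hoveyda–Grubbs catalyst RuCl2(H2IMes)(=CH–C6H4-2-OiPr) (5 mol %), toluene, 80 °C, 0.005 M
Reagents that add atoms: none
Why: Ring-closing metathesis between the propenyl group and the acrylate forms the butenolide with loss of propene; the trisubstituted iodoalkene is inert to the catalyst.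

Step 7
Reactants: 12 but-3-yn-1-ol
Product: 13 (but-3-yn-1-yloxy)(tert-butyl)dimethylsilane
Conditions: TBSCl, imidazole, CH2Cl2, 0 °C to rt
Reagents that add atoms: TBSCl (tert-butyldimethylsilyl chloride), CC(C)(C)[Si](C)(C)Cl
Why: Silyl ether formation masks the future C8 hydroxyl during carboalumination.

Step 8
Reactants: 13 (but-3-yn-1-yloxy)(tert-butyl)dimethylsilane; 14 oxirane
Product: 17 (3E)-6-[(tert-butyldimethylsilyl)oxy]-4-methylhex-3-en-1-ol, via alkenyldimethylalane 15 (not isolated), via lithium alkenylalanate 16 (not isolated)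
Conditions: Me3Al, Cp2ZrCl2 (20 mol %), CH2Cl2, 0 °C to rt; evaporate; n-BuLi, hexane/THF, −78 °C; then 14, −78 to 0 °C; aqueous Rochelle salt
Reagents that add atoms: trimethylaluminium, C[Al](C)C
Why: Negishi zirconium-catalysed syn-carboalumination sets the (E)-trisubstituted C1=C10 alkene and the C14 methyl, and the alanate opens oxirane with retention to add C2–C3.

Step 9
Reactants: 17 (3E)-6-[(tert-butyldimethylsilyl)oxy]-4-methylhex-3-en-1-ol
Product: 18 tert-butyl{[(3E)-6-[(4-methoxybenzyl)oxy]-3-methylhex-3-en-1-yl]oxy}dimethylsilane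
Conditions: NaH, 4-methoxybenzyl chloride, Bu4NI (cat.), THF/DMF, 0 °C to rt
Reagents that add atoms: 4-methoxybenzyl chloride, COc1ccc(CCl)cc1
Why: Williamson etherification gives a C3 protecting group that is orthogonal to both silyl ethers.

Step 10
Reactants: 18 tert-butyl{[(3E)-6-[(4-methoxybenzyl)oxy]-3-methylhex-3-en-1-yl]oxy}dimethylsilane
Product: 19 (3E)-6-[(4-methoxybenzyl)oxy]-3-methylhex-3-en-1-ol
Conditions: Bu4NF, THF, 0 °C to rt
Reagents that add atoms: none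
Why: Fluoride desilylation frees only the C8 hydroxyl.

Step 11
Reactants: 19 (3E)-6-[(4-methoxybenzyl)oxy]-3-methylhex-3-en-1-ol
Product: 20 (3E)-6-[(4-methoxybenzyl)oxy]-3-methylhex-3-enal
Conditions: Dess–Martin periodinane, NaHCO3, CH2Cl2, 0 °C; used crude at once
Reagents that add atoms: none
Why: Buffered Dess–Martin oxidation gives the β,γ-unsaturated aldehyde without isomerising it into conjugation.

Step 12
Reactants: 11 (5S)-3-(bromomethyl)-5-[(1Z)-3-[(tert-butyldimethylsilyl)oxy]-2-iodoprop-1-en-1-yl]furan-2(5H)-one; 20 (3E)-6-[(4-methoxybenzyl)oxy]-3-methylhex-3-enal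
Product: 21 (4R,5S)-5-[(1Z)-3-[(tert-butyldimethylsilyl)oxy]-2-iodoprop-1-en-1-yl]-4-[(1S,3E)-1-hydroxy-6-[(4-methoxybenzyl)oxy]-3-methylhex-3-en-1-yl]-3-methylideneoxolan-2-one
Conditions: CrCl2 (4 equiv), THF, 0 °C to rt
Reagents that add atoms: none
Why: Nozaki–Hiyama (Barbier-type) carbonyl allylation joins the two fragments: the trivalent allylchromium species adds through its γ-carbon (C7) in a closed chair transition state, anti to the C6 alkenyl group (6,7-trans), and with the aldehyde chain equatorial this gives the 8S alcohol (the 8-epimer), while the α-methylene lactone appears directly.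

Step 13
Reactants: 21 (4R,5S)-5-[(1Z)-3-[(tert-butyldimethylsilyl)oxy]-2-iodoprop-1-en-1-yl]-4-[(1S,3E)-1-hydroxy-6-[(4-methoxybenzyl)oxy]-3-methylhex-3-en-1-yl]-3-methylideneoxolan-2-one; 22 2-methylpropanoic acid
Product: 23 (1R,3E)-1-[(2S,3R)-2-[(1Z)-3-[(tert-butyldimethylsilyl)oxy]-2-iodoprop-1-en-1-yl]-4-methylidene-5-oxooxolan-3-yl]-6-[(4-methoxybenzyl)oxy]-3-methylhex-3-en-1-yl 2-methylpropanoate
Conditions: PPh3, DIAD, toluene, 0 °C to rt
Reagents that add atoms: none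
Why: Mitsunobu esterification installs the isobutyrate with clean SN2 inversion at C8, turning the 8S alcohol into the 8R ester of the target.

Step 14
Reactants: 23 (1R,3E)-1-[(2S,3R)-2-[(1Z)-3-[(tert-butyldimethylsilyl)oxy]-2-iodoprop-1-en-1-yl]-4-methylidene-5-oxooxolan-3-yl]-6-[(4-methoxybenzyl)oxy]-3-methylhex-3-en-1-yl 2-methylpropanoate
Product: 24 (1R,3E)-1-[(2S,3R)-2-[(1Z)-3-[(tert-butyldimethylsilyl)oxy]-2-iodoprop-1-en-1-yl]-4-methylidene-5-oxooxolan-3-yl]-6-hydroxy-3-methylhex-3-en-1-yl 2-methylpropanoate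
Conditions: DDQ, CH2Cl2/pH 7 buffer, 0 °C
Reagents that add atoms: none
Why: Oxidative cleavage of the 4-methoxybenzyl ether frees the C3 hydroxyl and leaves the silyl ether, esters, iodoalkene and alkenes untouched.

Step 15
Reactants: 24 (1R,3E)-1-[(2S,3R)-2-[(1Z)-3-[(tert-butyldimethylsilyl)oxy]-2-iodoprop-1-en-1-yl]-4-methylidene-5-oxooxolan-3-yl]-6-hydroxy-3-methylhex-3-en-1-yl 2-methylpropanoate
Product: 25 (1R,3E)-1-[(2S,3R)-2-[(1Z)-3-[(tert-butyldimethylsilyl)oxy]-2-iodoprop-1-en-1-yl]-4-methylidene-5-oxooxolan-3-yl]-3-methyl-6-oxohex-3-en-1-yl 2-methylpropanoate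
Conditions: Dess–Martin periodinane, NaHCO3, CH2Cl2, 0 °C; used crude at once
Reagents that add atoms: none
Why: Buffered Dess–Martin oxidation gives the C3 aldehyde under neutral conditions that tolerate the β,γ-alkene.

Step 16
Reactants: 25 (1R,3E)-1-[(2S,3R)-2-[(1Z)-3-[(tert-butyldimethylsilyl)oxy]-2-iodoprop-1-en-1-yl]-4-methylidene-5-oxooxolan-3-yl]-3-methyl-6-oxohex-3-en-1-yl 2-methylpropanoate
Product: 26 (1(10)E,3RS,4Z,6R,7R,8R)-15-[(tert-butyldimethylsilyl)oxy]-3-hydroxy-8-(2-methylpropanoyloxy)germacra-1(10),4,11(13)-trien-12,6-olide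
Conditions: CrCl2 (10 equiv), NiCl2 (0.1 equiv), DMSO/THF, 0.003 M, slow addition, rt
Reagents that add atoms: none
Why: Intramolecular Nozaki–Hiyama–Kishi reaction: zerovalent nickel inserts into the C–I bond, the alkenyl group passes to trivalent chromium and adds to the aldehyde, closing the ten-membered ring with retention of the (Z)-alkene; the C3 epimers are carried on together.

Step 17
Reactants: 26 (1(10)E,3RS,4Z,6R,7R,8R)-15-[(tert-butyldimethylsilyl)oxy]-3-hydroxy-8-(2-methylpropanoyloxy)germacra-1(10),4,11(13)-trien-12,6-olide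
Product: 27 (1(10)E,4Z,6R,7R,8R)-15-[(tert-butyldimethylsilyl)oxy]-8-(2-methylpropanoyloxy)-3-oxogermacra-1(10),4,11(13)-trien-12,6-olide
Conditions: Dess–Martin periodinane, NaHCO3, CH2Cl2, 0 °C
Reagents that add atoms: none
Why: Dess–Martin oxidation converges both C3 epimers on one enone under neutral conditions.

Step 18
Reactants: 27 (1(10)E,4Z,6R,7R,8R)-15-[(tert-butyldimethylsilyl)oxy]-8-(2-methylpropanoyloxy)-3-oxogermacra-1(10),4,11(13)-trien-12,6-olide
Product: 28 (1(10)E,3S,4Z,6R,7R,8R)-15-[(tert-butyldimethylsilyl)oxy]-3-hydroxy-8-(2-methylpropanoyloxy)germacra-1(10),4,11(13)-trien-12,6-olide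
Conditions: (R)-2-methyl-CBS-oxazaborolidine (1 equiv), catecholborane, toluene/CH2Cl2, −78 to −40 °C
Reagents that add atoms: none
Why: Corey–Bakshi–Shibata 1,2-reduction of the enone, with the substituted alkenyl branch (C4) as the large group, is expected to deliver hydride to the face that gives the 3S (3β) alcohol, and catecholborane at low temperature spares the lactone and alkenes.

Step 19
Reactants: 28 (1(10)E,3S,4Z,6R,7R,8R)-15-[(tert-butyldimethylsilyl)oxy]-3-hydroxy-8-(2-methylpropanoyloxy)germacra-1(10),4,11(13)-trien-12,6-olide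
Product: 29 (1R,3S,4Z,6R,7R,8R,10R)-15-[(tert-butyldimethylsilyl)oxy]-1,10-epoxy-3-hydroxy-8-(2-methylpropanoyloxy)germacra-4,11(13)-dien-12,6-olide
Conditions: mCPBA (1.1 equiv), NaHCO3, CH2Cl2, 0 °C
Reagents that add atoms: mCPBA (3-chloroperoxybenzoic acid), OOC(=O)c1cccc(Cl)c1
Why: Prilezhaev epoxidation is selective for the electron-rich (E)-1(10) alkene (C4=C5 carries three allylic oxygens and the lactone methylene is electron-poor), and attack on the exposed outer face should give the 1β,10α (1R,10R) oxirane found in natural 1,10-epoxygermacranolides.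

Step 20
Reactants: 29 (1R,3S,4Z,6R,7R,8R,10R)-15-[(tert-butyldimethylsilyl)oxy]-1,10-epoxy-3-hydroxy-8-(2-methylpropanoyloxy)germacra-4,11(13)-dien-12,6-olide
Product: 30 (1R,3S,4Z,6R,7R,8R,10R)-1,10-epoxy-3,15-dihydroxy-8-(2-methylpropanoyloxy)germacra-4,11(13)-dien-12,6-olide (CNP0219050.1)
Conditions: HF·pyridine, pyridine, THF, 0 °C
Reagents that add atoms: none
Why: Pyridine-buffered fluoride desilylation removes the primary silyl ether without opening the oxirane or adding to the α-methylene lactone.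

**Compound list**
1 | prop-2-yn-1-ol | C#CCO | starting material
2 | tert-butyldimethyl(prop-2-yn-1-yloxy)silane | C#CCO[Si](C)(C)C(C)(C)C | intermediate
3 | (E)-but-2-enal | C/C=C/C=O | starting material
4 | lithium 3-[(tert-butyldimethylsilyl)oxy]prop-1-yn-1-ide (lithium acetylide) | [Li]C#CCO[Si](C)(C)C(C)(C)C | intermediate
5 | rac-(5E)-1-[(tert-butyldimethylsilyl)oxy]hept-5-en-2-yn-4-ol | C/C=C/C(O)C#CCO[Si](C)(C)C(C)(C)C | intermediate
6 | (4S,5E)-1-[(tert-butyldimethylsilyl)oxy]hept-5-en-2-yn-4-ol | C/C=C/[C@H](O)C#CCO[Si](C)(C)C(C)(C)C | intermediate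
7 | sodium (5S)-3-{[(tert-butyldimethylsilyl)oxy]methyl}-2,2-bis(2-methoxyethoxy)-5-[(1E)-prop-1-en-1-yl]-2,5-dihydro-1,2-oxaluminol-2-uide (cyclic vinylalanate) | C/C=C/[C@@H]1O[Al-](OCCOC)(OCCOC)C(CO[Si](C)(C)C(C)(C)C)=C1.[Na+] | intermediate
8 | (2Z,4S,5E)-1-[(tert-butyldimethylsilyl)oxy]-2-iodohepta-2,5-dien-4-ol | C/C=C/[C@H](O)/C=C(\I)CO[Si](C)(C)C(C)(C)C | intermediate
9 | 2-(bromomethyl)prop-2-enoic acid | C=C(CBr)C(=O)O | starting material
10 | (2Z,4S,5E)-1-[(tert-butyldimethylsilyl)oxy]-2-iodohepta-2,5-dien-4-yl 2-(bromomethyl)prop-2-enoate | C/C=C/[C@H](OC(=O)C(=C)CBr)/C=C(\I)CO[Si](C)(C)C(C)(C)C | intermediate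
11 | (5S)-3-(bromomethyl)-5-[(1Z)-3-[(tert-butyldimethylsilyl)oxy]-2-iodoprop-1-en-1-yl]furan-2(5H)-one | BrCC1=C[C@@H](/C=C(\I)CO[Si](C)(C)C(C)(C)C)OC1=O | intermediate
12 | but-3-yn-1-ol | C#CCCO | starting material
13 | (but-3-yn-1-yloxy)(tert-butyl)dimethylsilane | C#CCCO[Si](C)(C)C(C)(C)C | intermediate
14 | oxirane | C1CO1 | starting material
15 | [(1E)-4-[(tert-butyldimethylsilyl)oxy]-2-methylbut-1-en-1-yl]dimethylalane | C[Al](C)/C=C(\C)CCO[Si](C)(C)C(C)(C)C | intermediate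
16 | lithium butyl[(1E)-4-[(tert-butyldimethylsilyl)oxy]-2-methylbut-1-en-1-yl]dimethylalanate | [Li+].CCCC[Al-](C)(C)/C=C(\C)CCO[Si](C)(C)C(C)(C)C | intermediate
17 | (3E)-6-[(tert-butyldimethylsilyl)oxy]-4-methylhex-3-en-1-ol | OCC/C=C(\C)CCO[Si](C)(C)C(C)(C)C | intermediate
18 | tert-butyl{[(3E)-6-[(4-methoxybenzyl)oxy]-3-methylhex-3-en-1-yl]oxy}dimethylsilane | COc1ccc(COCC/C=C(\C)CCO[Si](C)(C)C(C)(C)C)cc1 | intermediate
19 | (3E)-6-[(4-methoxybenzyl)oxy]-3-methylhex-3-en-1-ol | COc1ccc(COCC/C=C(\C)CCO)cc1 | intermediate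
20 | (3E)-6-[(4-methoxybenzyl)oxy]-3-methylhex-3-enal | COc1ccc(COCC/C=C(\C)CC=O)cc1 | intermediate
21 | (4R,5S)-5-[(1Z)-3-[(tert-butyldimethylsilyl)oxy]-2-iodoprop-1-en-1-yl]-4-[(1S,3E)-1-hydroxy-6-[(4-methoxybenzyl)oxy]-3-methylhex-3-en-1-yl]-3-methylideneoxolan-2-one | C=C1C(=O)O[C@H](/C=C(\I)CO[Si](C)(C)C(C)(C)C)[C@H]1[C@@H](O)C/C(C)=C/CCOCc1ccc(OC)cc1 | intermediate
22 | 2-methylpropanoic acid | CC(C)C(=O)O | starting material
23 | (1R,3E)-1-[(2S,3R)-2-[(1Z)-3-[(tert-butyldimethylsilyl)oxy]-2-iodoprop-1-en-1-yl]-4-methylidene-5-oxooxolan-3-yl]-6-[(4-methoxybenzyl)oxy]-3-methylhex-3-en-1-yl 2-methylpropanoate | C=C1C(=O)O[C@H](/C=C(\I)CO[Si](C)(C)C(C)(C)C)[C@H]1[C@H](OC(=O)C(C)C)C/C(C)=C/CCOCc1ccc(OC)cc1 | intermediate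
24 | (1R,3E)-1-[(2S,3R)-2-[(1Z)-3-[(tert-butyldimethylsilyl)oxy]-2-iodoprop-1-en-1-yl]-4-methylidene-5-oxooxolan-3-yl]-6-hydroxy-3-methylhex-3-en-1-yl 2-methylpropanoate | C=C1C(=O)O[C@H](/C=C(\I)CO[Si](C)(C)C(C)(C)C)[C@H]1[C@H](OC(=O)C(C)C)C/C(C)=C/CCO | intermediate
25 | (1R,3E)-1-[(2S,3R)-2-[(1Z)-3-[(tert-butyldimethylsilyl)oxy]-2-iodoprop-1-en-1-yl]-4-methylidene-5-oxooxolan-3-yl]-3-methyl-6-oxohex-3-en-1-yl 2-methylpropanoate | C=C1C(=O)O[C@H](/C=C(\I)CO[Si](C)(C)C(C)(C)C)[C@H]1[C@H](OC(=O)C(C)C)C/C(C)=C/CC=O | intermediate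
26 | (1(10)E,3RS,4Z,6R,7R,8R)-15-[(tert-butyldimethylsilyl)oxy]-3-hydroxy-8-(2-methylpropanoyloxy)germacra-1(10),4,11(13)-trien-12,6-olide (C3 epimer mixture) | C=C1C(=O)O[C@@H]2/C=C(/CO[Si](C)(C)C(C)(C)C)C(O)C/C=C(\C)C[C@@H](OC(=O)C(C)C)[C@@H]12 | intermediate
27 | (1(10)E,4Z,6R,7R,8R)-15-[(tert-butyldimethylsilyl)oxy]-8-(2-methylpropanoyloxy)-3-oxogermacra-1(10),4,11(13)-trien-12,6-olide | C=C1C(=O)O[C@@H]2/C=C(/CO[Si](C)(C)C(C)(C)C)C(=O)C/C=C(\C)C[C@@H](OC(=O)C(C)C)[C@@H]12 | intermediate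
28 | (1(10)E,3S,4Z,6R,7R,8R)-15-[(tert-butyldimethylsilyl)oxy]-3-hydroxy-8-(2-methylpropanoyloxy)germacra-1(10),4,11(13)-trien-12,6-olide | C=C1C(=O)O[C@@H]2/C=C(/CO[Si](C)(C)C(C)(C)C)[C@@H](O)C/C=C(\C)C[C@@H](OC(=O)C(C)C)[C@@H]12 | intermediate
29 | (1R,3S,4Z,6R,7R,8R,10R)-15-[(tert-butyldimethylsilyl)oxy]-1,10-epoxy-3-hydroxy-8-(2-methylpropanoyloxy)germacra-4,11(13)-dien-12,6-olide | C=C1C(=O)O[C@@H]2/C=C(/CO[Si](C)(C)C(C)(C)C)[C@@H](O)C[C@H]3O[C@]3(C)C[C@@H](OC(=O)C(C)C)[C@@H]12 | intermediate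
30 | (1R,3S,4Z,6R,7R,8R,10R)-1,10-epoxy-3,15-dihydroxy-8-(2-methylpropanoyloxy)germacra-4,11(13)-dien-12,6-olide (CNP0219050.1) | C=C1C(=O)O[C@@H]2/C=C(/CO)[C@@H](O)C[C@H]3O[C@]3(C)C[C@@H](OC(=O)C(C)C)[C@@H]12 | target

**Totals**
Total step count: 20. Longest linear sequence: 15 steps (steps 1–6, then 12–20); the aldehyde branch (steps 7–11) is 5 steps.

**Steps most likely to fail, with fallbacks**

Step 16 (ten-membered Nozaki–Hiyama–Kishi closure; risks are ring strain, oligomerisation and loss of the sensitive β,γ-unsaturated aldehyde). The fallback closes the same C3–C4 bond by an acyl cross-coupling instead of a carbonyl addition. It sets out from 24. Pd(PPh3)4-catalysed exchange with Me3SnSnMe3 gives the alkenylstannane alcohol F2. Dess–Martin oxidation gives the stannyl aldehyde F3. NaClO2/NaH2PO4/2-methyl-2-butene gives the stannyl carboxylic acid F4. 1-Chloro-N,N,2-trimethylprop-1-en-1-amine converts it into the stannyl acid chloride F5, which is cyclised at high dilution by intramolecular acyl Stille coupling (Pd2(dba)3, tri(2-furyl)phosphine, toluene). This delivers the enone directly and returns to the route at 27.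

Step 13 (Mitsunobu inversion at the hindered C8 carbinol; risks are low conversion and elimination). The fallback replaces the redox condensation by a sulfonate displacement. It sets out from 21. MsCl/Et3N in CH2Cl2 at −20 °C gives the C8 methanesulfonate F1, which is displaced with inversion by CsO2CCHMe2 with 18-crown-6 in toluene at 60 °C. It returns to the route at 23.

Step 19 (facial selectivity of the macrocyclic epoxidation). If the peracid delivers oxygen to the wrong face, the fallback inverts the facial outcome through a halohydrin. It sets out from 28. N-Bromosuccinimide in THF/H2O at 0 °C forms the bromonium ion on the exposed face and water opens it anti at C10, giving the 1-bromo-10-hydroxy compound F6. DBU in CH2Cl2 then closes the oxirane by displacement of bromide, placing oxygen on the face opposite to the one first attacked. It returns to the route at 29.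

**Further compounds**
F1 | step 13 | (1S,3E)-1-[(2S,3S)-2-[(1Z)-3-[(tert-butyldimethylsilyl)oxy]-2-iodoprop-1-en-1-yl]-4-methylidene-5-oxooxolan-3-yl]-6-[(4-methoxybenzyl)oxy]-3-methylhex-3-en-1-yl methanesulfonate | C=C1C(=O)O[C@H](/C=C(\I)CO[Si](C)(C)C(C)(C)C)[C@H]1[C@@H](OS(C)(=O)=O)C/C(C)=C/CCOCc1ccc(OC)cc1
F2 | step 16 | (1R,3E)-1-[(2S,3R)-2-[(1Z)-3-[(tert-butyldimethylsilyl)oxy]-2-(trimethylstannyl)prop-1-en-1-yl]-4-methylidene-5-oxooxolan-3-yl]-6-hydroxy-3-methylhex-3-en-1-yl 2-methylpropanoate | C=C1C(=O)O[C@H](/C=C(\[Sn](C)(C)C)CO[Si](C)(C)C(C)(C)C)[C@H]1[C@H](OC(=O)C(C)C)C/C(C)=C/CCO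
F3 | step 16 | (1R,3E)-1-[(2S,3R)-2-[(1Z)-3-[(tert-butyldimethylsilyl)oxy]-2-(trimethylstannyl)prop-1-en-1-yl]-4-methylidene-5-oxooxolan-3-yl]-3-methyl-6-oxohex-3-en-1-yl 2-methylpropanoate | C=C1C(=O)O[C@H](/C=C(\[Sn](C)(C)C)CO[Si](C)(C)C(C)(C)C)[C@H]1[C@H](OC(=O)C(C)C)C/C(C)=C/CC=O
F4 | step 16 | (3E,6R)-6-[(2S,3R)-2-[(1Z)-3-[(tert-butyldimethylsilyl)oxy]-2-(trimethylstannyl)prop-1-en-1-yl]-4-methylidene-5-oxooxolan-3-yl]-4-methyl-6-(2-methylpropanoyloxy)hex-3-enoic acid | C=C1C(=O)O[C@H](/C=C(\[Sn](C)(C)C)CO[Si](C)(C)C(C)(C)C)[C@H]1[C@H](OC(=O)C(C)C)C/C(C)=C/CC(O)=O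
F5 | step 16 | (3E,6R)-6-[(2S,3R)-2-[(1Z)-3-[(tert-butyldimethylsilyl)oxy]-2-(trimethylstannyl)prop-1-en-1-yl]-4-methylidene-5-oxooxolan-3-yl]-4-methyl-6-(2-methylpropanoyloxy)hex-3-enoyl chloride | C=C1C(=O)O[C@H](/C=C(\[Sn](C)(C)C)CO[Si](C)(C)C(C)(C)C)[C@H]1[C@H](OC(=O)C(C)C)C/C(C)=C/CC(Cl)=O
F6 | step 19 | (1S,3S,4Z,6R,7R,8R,10R)-1-bromo-15-[(tert-butyldimethylsilyl)oxy]-3,10-dihydroxy-8-(2-methylpropanoyloxy)germacra-4,11(13)-dien-12,6-olide | C=C1C(=O)O[C@@H]2/C=C(/CO[Si](C)(C)C(C)(C)C)[C@@H](O)C[C@H](Br)[C@@](O)(C)C[C@@H](OC(=O)C(C)C)[C@@H]12
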